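The rate constants were drawn at random within sensible limits; the flask was simulated.

Amounts come first here: the substrate sits in the first phase, its reagent is charged behind a phase boundary, and target, once made, can meet substrate, decompose or escape into the second phase.

substrate 0.092 M; reagent in the second phase 2.00 equiv; protic impurity 9.20 mM; time 50 s; volume of the second phase over the first 1.0

    target → decomposed product (k1 = 0.024 s⁻¹)
    substrate + target → side product (k2 = 0.74 M⁻¹ s⁻¹)
    substrate + reagent in the reaction phase → target (k3 = 32 M⁻¹ s⁻¹)
    reagent in the reaction phase + protic impurity → quenched reagent (k4 = 1.9 M⁻¹ s⁻¹)
    crystals ⇌ target, rate k5*(cs5 - [target]) while solid is left; crystals form when [target] > cs5 (cs5 = 0.091 M, k5 = 0.15 s⁻¹)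
    target ⇌ product in the second phase, rate k6*([target] - [product in the second phase]/K6) per volume of the first phase (K6 = 2.8, k6 = 0.024 s⁻¹)
    reagent in the reaction phase ⇌ reagent in the second phase, rate k7*([reagent in the reaction phase] - [reagent in the second phase]/K7) per volume of the first phase (K7 = 1.1, k7 = 0.083 s⁻¹)

* how much target and product in the second phase and crystals together there is at 50 s, in percent of the substrate charged
* concentration of target in solution at 12 s, in percent of saturation
* the change that raises the amount of target and product in the second phase and crystals together at 50 s, in percent of the substrate charged most ("none" if none brings more than 2 percentage points) (beta / theta / alpha / delta / none)
* amount of target and product in the second phase and crystals together at 50 s, in percent of the substrate charged, after beta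

- percent here means substrate units held: one side product counts as two
- what is said of target includes product in the second phase and crystals
- in the second phase: reagent in the second phase, product in the second phase; everything else is in the first
- charges count per volume of the first phase; a concentration in a rate is the amount of a species over the volume of its own phase; every rate counts per litre of the first phase
- crystals is a solid; its amount is given per volume of the solution
- run time (flask): 50 s

**Feed time.** At its starting rate the transfer delivers one equivalent of reagent in 6.63 s, while the reaction with substrate takes up reagent in about 0.340 s, so you take the reagent transfer as the rate-limiting step while substrate lasts, and let substrate fall roughly linearly over that time. Integrating the side reaction over that falling substrate and rising target costs you 15.0% of the substrate units, which leaves 85.0% made as target. That is 0.0782 M, below the solubility 0.091 M, so you expect no crystals.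

**Bench rule.** The usual rule for a protected product assumes quick partition, so that target decays at the decomposition constant times the first-phase share at equilibrium, 26.3%. Applied honestly this gives 0.00632 s⁻¹ and 62.0% left at the end. But the rule needs transfer to outrun decomposition, and the ratio of their constants is 1.00, so it stops working here.

**Escape share.** Use instead the escape share, the transfer coefficient over the sum of transfer coefficient and decomposition constant, which is, backflow aside, the fraction of dissolved target that reaches the second phase before decomposing: 50.0%. Backflow aside, dissolved target empties with a time of 20.8 s, shorter than the run, so, ignoring backflow and the dissolved remainder, you commit to y = 42.5%. Letting made target decay from the middle of the feed gives c(target) at 12 s as 56.6% of saturation. Halving the feed time halves the loss, so yb = 46.2%. Doubled transfer gains 14 percentage points against 3.8 points for either reagent change, so you choose delta.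

**The forecast.** It gives y = 45%, sat = 58% and yb = 47.5%, and picks delta, holding that “faster extraction into the protective second phase” helps more than a few points of reagent supply. Its y stands above yours.

**The flask.** The simulation gives y = 43.5%, sat = 57.2% and yb = 45.9%, and delta wins with 7.3 points, against 3.3 points for theta and 2.4 points for beta, so the forecast held. In this flask substrate stood at 41.9% after 5.00 s and 0% after 25.0 s, while side product reached 18.1%. Decomposition and net transfer of dissolved target came to 38.4% and 30.0% by 50.0 s, a split of 43.9% to the second phase against the escape share 50.0%, and at that time 30.0% stood in the second phase out of the 43.5% of target held in all its forms.

**Dilute neighbour.** In the neighbour flask with 0.023 M of substrate, the reckoning keeps feed time and escape share as they were and shrinks the side loss with concentration, so it gives 48.1%. The simulation of that flask gives 50.3%.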